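**Plan**

- Retrosynthetic cuts: the C7′–N amide to the aminocyclopentenone, the N–C2 enamide bond to (2E,4R)-4-methyloct-2-enamide, the C1′=C2′ alkene to a sorbate-derived C6 phosphonate, and in the core the ring bonds C1–C2 and C3–C4.
- Enabling feature: with the six-membered ring numbered C1 (ketone), C2 (N-bearing), C3, C4 (carbinol), C5 and C6 (oxirane), C4 carries both OH and the chain carbon C1′ and lies 1,4 to the oxygen-bearing C1. These are the two bridgeheads of a [4+2] adduct of 3-hydroxy-2-pyrone: the lactone bridge supplies C1′ and the C1 oxygen, and the alkene bridge is C5=C6.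
- Forward order: cycloaddition with phenyl vinyl sulfone closes the carbocycle; epoxidation adds the oxirane; lactone reduction and Horner–Wadsworth–Emmons reaction join the triene; oxidation at C1 with loss of sulfinate gives the enone; C2 iodination and copper-catalysed amidation join the upper chain; fluoride deprotection and amide coupling to the five-membered ring finish.
- Stereochemistry: C4 comes from the cinchona-catalysed cycloaddition; C5 and C6 come from the bicyclic lactone template (the endo sulfone blocks one face, so the oxirane ends cis to C1′ and trans to C4–OH); the side-chain (R) centre comes from an Evans methylation; the E alkenes come from stabilised phosphorus reagents.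

Key step: step 1

Assumption: the catalyst pseudoenantiomer (quinine or quinidine series) that delivers the (1R,4R,8R) adduct 3 is chosen by trial, the same conditions serving for either.
Assumption: 2-amino-3-hydroxycyclopent-2-en-1-one hydrochloride (25) is treated as a purchasable building block.

**Route**

Step 1
Reactants: 1 3-hydroxy-2H-pyran-2-one; 2 phenyl vinyl sulfone
Product: 3 (1R,4R,8R)-4-hydroxy-8-(phenylsulfonyl)-2-oxabicyclo[2.2.2]oct-5-en-3-one (endo adduct: sulfonyl group syn to the C5=C6 bridge)
Conditions: 9-O-(9-phenanthryl)cupreine or 9-O-(9-phenanthryl)cupreidine (10 mol %, the appropriate pseudoenantiomer for 3), EtOAc, 0 °C to rt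
Reagents that add atoms: none
Why: The quinuclidine nitrogen deprotonates the 3-hydroxyl group to a dienolate ion pair with a raised HOMO while the 6′-OH of the catalyst hydrogen-bonds to a sulfonyl oxygen, so that pyrone C6 (future ring C1) attacks the sulfone β-carbon and the α-sulfonyl carbon bonds to pyrone C3 (future ring C4), either as an asynchronous [4πs+2πs] cycloaddition or as a vinylogous Michael addition followed by aldol closure. The closest known reaction type is the amine-base and cinchona-alkaloid catalysed Diels-Alder reaction of 3-hydroxy-2-pyrones with electron-poor alkenes, and 6′-hydroxy cinchona catalysts of this kind are known to activate vinyl sulfones as Michael acceptors. The six-membered carbocycle closes when the second C–C bond forms, suprafacially across the diene if concerted or as a 6-exo-trig aldol onto the C3 ketone if stepwise, and the lactone remains as the third bridge of a 2-oxabicyclo[2.2.2]octenone. The two bridgeheads (ring C1 and C4) are set together by the diene face that the catalyst leaves open, and ring C3 by endo approach, the sulfonyl group lying under the diene and ending syn to the new C5=C6 bridge. The step needs regio-, endo- and enantiofacial selectivity: the oxido donor at one diene terminus makes the other terminus the nucleophilic carbon, which fixes the 4-hydroxy-8-sulfonyl pattern, and the bifunctional catalyst holding both partners in one ion-paired, hydrogen-bonded assembly should secure the other two.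

Step 2
Reactants: 3 (1R,4R,8R)-4-hydroxy-8-(phenylsulfonyl)-2-oxabicyclo[2.2.2]oct-5-en-3-one
Product: 4 5,6-epoxide of 3, oxirane oxygen on the face of the former alkene bridge that looks toward the lactone bridge (anti to the sulfonyl group)
Conditions: mCPBA, NaHCO3, CH2Cl2, 0 °C to rt
Reagents that add atoms: mCPBA, OOC(=O)c1cccc(Cl)c1
Why: Prilezhaev epoxidation of the strained bicyclic alkene should occur on the face next to the lactone bridge because the endo phenylsulfonyl group on the ethano bridge covers the other face, which sets both oxirane carbons with the oxygen cis to C1′ and trans to the C4 hydroxyl.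

Step 3
Reactants: 4 epoxy hydroxy lactone
Product: 5 4-O-triethylsilyl ether of 4
Conditions: Et3SiOTf, 2,6-lutidine, CH2Cl2, −78 to 0 °C
Reagents that add atoms: triethylsilyl triflate, CC[Si](CC)(CC)OS(=O)(=O)C(F)(F)F
Why: Silyl triflate with a hindered pyridine base is the standard silylation of a tertiary alcohol, and the ether blocks retro-aldol loss of the sulfonyl carbanion and α-ketol rearrangement once the lactone carbonyl is reduced; the oxirane has only bridgehead neighbours and cannot eliminate.

Step 4
Reactants: 5 silylated epoxy lactone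
Product: 6 lactol of 5 (lactone C=O reduced to CH–OH, mixture of anomers)
Conditions: i-Bu2AlH (1.2 equiv), CH2Cl2, −78 °C; aq potassium sodium tartrate
Reagents that add atoms: none
Why: Partial lactone reduction by i-Bu2AlH at −78 °C stops at the aluminium hemiacetal, which gives the lactol on work-up; sulfone, oxirane and silyl ether are inert at this temperature, and the lactol centre is of no consequence because it becomes sp2 in step 8.

Step 5
Reactants: 7 sorbic acid
Product: 8 2-(trimethylsilyl)ethyl (2E,4E)-hexa-2,4-dienoate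
Conditions: Me3SiCH2CH2OH, EDC·HCl, DMAP, CH2Cl2, 0 °C to rt
Reagents that add atoms: 2-(trimethylsilyl)ethanol, C[Si](C)(C)CCO
Why: Steglich esterification installs an ester that should withstand radical bromination, phosphite, amide bases and copper catalysis and is later cleaved by fluoride together with the silyl ether.

Step 6
Reactants: 8 2-(trimethylsilyl)ethyl sorbate
Product: 9 2-(trimethylsilyl)ethyl (2E,4E)-6-bromohexa-2,4-dienoate
Conditions: NBS, AIBN (cat.), PhCF3, 80 °C
Reagents that add atoms: N-bromosuccinimide, O=C1CCC(=O)N1Br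
Why: Wohl–Ziegler bromination, in which hydrogen abstraction from the terminal methyl gives a pentadienyl radical that is brominated at the terminus so that the conjugated (2E,4E)-dienoate is kept.

Step 7
Reactants: 9 2-(trimethylsilyl)ethyl (2E,4E)-6-bromohexa-2,4-dienoate
Product: 10 2-(trimethylsilyl)ethyl (2E,4E)-6-(diethoxyphosphoryl)hexa-2,4-dienoate
Conditions: P(OEt)3, neat, 120 °C
Reagents that add atoms: triethyl phosphite, CCOP(OCC)OCC
Why: Michaelis–Arbuzov reaction of a primary allylic bromide with triethyl phosphite, driven by loss of bromoethane.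

Step 8
Reactants: 6 lactol; 10 2-(trimethylsilyl)ethyl (2E,4E)-6-(diethoxyphosphoryl)hexa-2,4-dienoate
Product: 12 2-(trimethylsilyl)ethyl (2E,4E,6E)-7-[5,6-epoxy-1-hydroxy-3-(phenylsulfonyl)-4-(triethylsilyloxy)cyclohex-4-yl]hepta-2,4,6-trienoate, via ring-opened hydroxy aldehyde 11 (not isolated)
Conditions: 10 (2.5 equiv), LiN(SiMe3)2 (2.4 equiv), THF, −78 °C; then 6, −78 to 0 °C
Reagents that add atoms: none
Why: Horner–Wadsworth–Emmons olefination, in which the lactol opens to the hydroxy aldehyde under the basic conditions and the ester-stabilised extended phosphonate anion adds through its α-carbon to give the E alkene; the anion is too weak a base to remove the α-sulfonyl hydrogen, and the C1 alkoxide is cis to the oxirane, so Payne migration is geometrically excluded.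

Step 9
Reactants: 12 hydroxy sulfone trienoate
Product: 14 2-(trimethylsilyl)ethyl (2E,4E,6E)-7-[(4R,5R,6S)-5,6-epoxy-1-oxo-4-(triethylsilyloxy)cyclohex-2-en-4-yl]hepta-2,4,6-trienoate, via beta-sulfonyl ketone 13 (not isolated)
Conditions: Dess–Martin periodinane, NaHCO3, CH2Cl2, 0 °C to rt; then Et3N, 0 °C
Reagents that add atoms: none
Why: Dess–Martin oxidation of the secondary alcohol gives a β-sulfonyl ketone whose only enolisable position is C2, so Et3N should trigger E1cB loss of benzenesulfinate to the C2=C3 enone; the C1 and C3 stereocentres are removed here.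

Step 10
Reactants: 14 epoxy enone
Product: 15 2-(trimethylsilyl)ethyl (2E,4E,6E)-7-[(4R,5R,6S)-5,6-epoxy-2-iodo-1-oxo-4-(triethylsilyloxy)cyclohex-2-en-4-yl]hepta-2,4,6-trienoate
Conditions: I2, pyridine, DMAP (cat.), CH2Cl2, 0 °C to rt, dark
Reagents that add atoms: iodine, II
Why: Baylis–Hillman-type α-iodination of a cyclic enone (the pyridine base adds at C3, the enolate is iodinated at C2, the base is expelled), a reaction type used on 4,4-disubstituted and epoxide-bearing cyclohexenones; the acyclic trienoate is not activated under these conditions.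

Step 11
Reactants: 16 (R)-4-benzyloxazolidin-2-one; 17 hexanoyl chloride
Product: 18 (R)-4-benzyl-3-hexanoyloxazolidin-2-one
Conditions: n-BuLi, THF, −78 °C; then 17, −78 to 0 °C
Reagents that add atoms: none
Why: N-Acylation of the lithiated oxazolidinone by an acid chloride.

Step 12
Reactants: 18 (R)-4-benzyl-3-hexanoyloxazolidin-2-one
Product: 19 (R)-4-benzyl-3-[(R)-2-methylhexanoyl]oxazolidin-2-one
Conditions: NaN(SiMe3)2, THF, −78 °C; then MeI
Reagents that add atoms: iodomethane, CI
Why: Evans alkylation, in which the chelated Z sodium enolate is methylated on the face away from the benzyl group; with the (R)-auxiliary this sets the (R) configuration at the α-carbon, the later C4 of the octenoyl chain.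

Step 13
Reactants: 19 (R)-4-benzyl-3-[(R)-2-methylhexanoyl]oxazolidin-2-one
Product: 20 (R)-2-methylhexan-1-ol
Conditions: LiBH4, MeOH (1 equiv), Et2O, 0 °C
Reagents that add atoms: none
Why: Reductive removal of the auxiliary, in which LiBH4 attacks the exocyclic imide carbonyl and gives the primary alcohol without touching the α-stereocentre, the oxazolidinone being recovered.

Step 14
Reactants: 20 (R)-2-methylhexan-1-ol
Product: 22 (2E,4R)-4-methyloct-2-enamide, via (R)-2-methylhexanal 21 (not isolated)
Conditions: (COCl)2, DMSO, CH2Cl2, −78 °C; Et3N; then Ph3P=CHCONH2, −78 °C to rt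
Reagents that add atoms: (carbamoylmethylene)triphenylphosphorane, NC(=O)C=P(c1ccccc1)(c1ccccc1)c1ccccc1
Why: Swern oxidation followed in the same flask by a Wittig reaction with an amide-stabilised ylide traps the epimerisable α-branched aldehyde as it forms and should give the E enamide.

Step 15
Reactants: 15 iodo epoxy enone; 22 (2E,4R)-4-methyloct-2-enamide
Product: 23 2-(trimethylsilyl)ethyl (2E,4E,6E)-7-[(4R,5R,6S)-5,6-epoxy-2-[(2E,4R)-4-methyloct-2-enoylamino]-1-oxo-4-(triethylsilyloxy)cyclohex-2-en-4-yl]hepta-2,4,6-trienoate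
Conditions: CuI (10 mol %), MeNHCH2CH2NHMe (20 mol %), Cs2CO3, THF, 50 °C
Reagents that add atoms: none
Why: Goldberg-type copper-catalysed N-vinylation of a primary amide by a vinyl iodide, a reaction type established for vinyl iodides including α-iodoenones; C4 is quaternary and the oxirane carbons carry no hydrogen that the carbonate could remove.

Step 16
Reactants: 23 fully protected enamide
Product: 24 (2E,4E,6E)-7-[(4R,5R,6S)-5,6-epoxy-4-hydroxy-2-[(2E,4R)-4-methyloct-2-enoylamino]-1-oxocyclohex-2-en-4-yl]hepta-2,4,6-trienoic acid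
Conditions: (Me2N)3S+ Me3SiF2− (TASF), DMF, 0 °C to rt; aq NH4Cl
Reagents that add atoms: none
Why: Fluoride-induced desilylation, in which fluoride attacks silicon in the 2-(trimethylsilyl)ethyl ester (fragmentation to ethene and carboxylate) and in the triethylsilyl ether; the anhydrous, weakly basic difluorosilicate avoids hydroxide that could open the epoxy ketone.

Step 17
Reactants: 24 hydroxy trienoic acid; 25 2-amino-3-hydroxycyclopent-2-en-1-one hydrochloride
Product: 26 CNP0259807.5, (2E,4R)-N-[(4R,5R,6S)-5,6-epoxy-4-hydroxy-4-[(1E,3E,5E)-7-[(2-hydroxy-5-oxocyclopent-1-en-1-yl)amino]-7-oxohepta-1,3,5-trien-1-yl]-1-oxocyclohex-2-en-2-yl]-4-methyloct-2-enamide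
Conditions: EDC·HCl, HOBt, N-methylmorpholine, DMF, 0 °C to rt
Reagents that add atoms: none
Why: Carbodiimide-mediated amide coupling with HOBt, in which the activated acid acylates the amino group of the vinylogous acid (any O-acyl isomer passes its acyl group to nitrogen), while the tertiary C4 hydroxyl and the enamide N–H should not be acylated.

**Compound list**

1 | 3-hydroxy-2H-pyran-2-one | O=C1OC=CC=C1O | starting material
2 | phenyl vinyl sulfone | C=CS(=O)(=O)c1ccccc1 | starting material
3 | (1R,4R,8R)-4-hydroxy-8-(phenylsulfonyl)-2-oxabicyclo[2.2.2]oct-5-en-3-one, endo adduct | O=C1O[C@H]2C=C[C@]1(O)[C@H](S(=O)(=O)c1ccccc1)C2 | intermediate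
4 | 5,6-epoxide of 3, oxirane oxygen syn to the lactone bridge and anti to the sulfonyl group | O=C1O[C@H]2[C@H]3O[C@H]3[C@]1(O)[C@H](S(=O)(=O)c1ccccc1)C2 | intermediate
5 | 4-O-triethylsilyl ether of 4 | O=C1O[C@H]2[C@H]3O[C@H]3[C@]1(O[Si](CC)(CC)CC)[C@H](S(=O)(=O)c1ccccc1)C2 | intermediate
6 | lactol of 5, anomeric mixture | OC1O[C@H]2[C@H]3O[C@H]3[C@]1(O[Si](CC)(CC)CC)[C@H](S(=O)(=O)c1ccccc1)C2 | intermediate
7 | sorbic acid | C/C=C/C=C/C(O)=O | starting material
8 | 2-(trimethylsilyl)ethyl (2E,4E)-hexa-2,4-dienoate | C/C=C/C=C/C(=O)OCC[Si](C)(C)C | intermediate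
9 | 2-(trimethylsilyl)ethyl (2E,4E)-6-bromohexa-2,4-dienoate | BrC/C=C/C=C/C(=O)OCC[Si](C)(C)C | intermediate
10 | 2-(trimethylsilyl)ethyl (2E,4E)-6-(diethoxyphosphoryl)hexa-2,4-dienoate | CCOP(=O)(OCC)C/C=C/C=C/C(=O)OCC[Si](C)(C)C | intermediate
11 | ring-opened hydroxy aldehyde: 5,6-epoxy-1-hydroxy-3-(phenylsulfonyl)-4-(triethylsilyloxy)cyclohexane-4-carbaldehyde (ring numbering of the plan; C1–OH, oxirane oxygen and CHO on one face, OSiEt3 and sulfonyl on the other) | O=C[C@@]1(O[Si](CC)(CC)CC)[C@H](S(=O)(=O)c2ccccc2)C[C@@H](O)[C@H]2O[C@@H]12 | intermediate (not isolated)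
12 | 2-(trimethylsilyl)ethyl (2E,4E,6E)-7-[5,6-epoxy-1-hydroxy-3-(phenylsulfonyl)-4-(triethylsilyloxy)cyclohex-4-yl]hepta-2,4,6-trienoate (faces as in 11) | C[Si](C)(C)CCOC(=O)/C=C/C=C/C=C/[C@@]1(O[Si](CC)(CC)CC)[C@H](S(=O)(=O)c2ccccc2)C[C@@H](O)[C@H]2O[C@@H]12 | intermediate
13 | β-sulfonyl ketone: 1-oxo analogue of 12 | C[Si](C)(C)CCOC(=O)/C=C/C=C/C=C/[C@@]1(O[Si](CC)(CC)CC)[C@H](S(=O)(=O)c2ccccc2)CC(=O)[C@H]2O[C@@H]12 | intermediate (not isolated)
14 | 2-(trimethylsilyl)ethyl (2E,4E,6E)-7-[(4R,5R,6S)-5,6-epoxy-1-oxo-4-(triethylsilyloxy)cyclohex-2-en-4-yl]hepta-2,4,6-trienoate | C[Si](C)(C)CCOC(=O)/C=C/C=C/C=C/[C@@]1(O[Si](CC)(CC)CC)C=CC(=O)[C@H]2O[C@@H]12 | intermediate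
15 | 2-iodo derivative of 14 | C[Si](C)(C)CCOC(=O)/C=C/C=C/C=C/[C@@]1(O[Si](CC)(CC)CC)C=C(I)C(=O)[C@H]2O[C@@H]12 | intermediate
16 | (R)-4-benzyloxazolidin-2-one | O=C1N[C@H](Cc2ccccc2)CO1 | starting material
17 | hexanoyl chloride | CCCCCC(=O)Cl | starting material
18 | (R)-4-benzyl-3-hexanoyloxazolidin-2-one | CCCCCC(=O)N1[C@H](Cc2ccccc2)COC1=O | intermediate
19 | (R)-4-benzyl-3-[(R)-2-methylhexanoyl]oxazolidin-2-one | CCCC[C@@H](C)C(=O)N1[C@H](Cc2ccccc2)COC1=O | intermediate
20 | (R)-2-methylhexan-1-ol | CCCC[C@@H](C)CO | intermediate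
21 | (R)-2-methylhexanal | CCCC[C@@H](C)C=O | intermediate (not isolated)
22 | (2E,4R)-4-methyloct-2-enamide | CCCC[C@@H](C)/C=C/C(N)=O | intermediate
23 | 2-[(2E,4R)-4-methyloct-2-enoylamino] derivative of 14 | C[Si](C)(C)CCOC(=O)/C=C/C=C/C=C/[C@@]1(O[Si](CC)(CC)CC)C=C(NC(=O)/C=C/[C@H](C)CCCC)C(=O)[C@H]2O[C@@H]12 | intermediate
24 | (2E,4E,6E)-7-[(4R,5R,6S)-5,6-epoxy-4-hydroxy-2-[(2E,4R)-4-methyloct-2-enoylamino]-1-oxocyclohex-2-en-4-yl]hepta-2,4,6-trienoic acid | OC(=O)/C=C/C=C/C=C/[C@@]1(O)C=C(NC(=O)/C=C/[C@H](C)CCCC)C(=O)[C@H]2O[C@@H]12 | intermediate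
25 | 2-amino-3-hydroxycyclopent-2-en-1-one hydrochloride | NC1=C(O)CCC1=O.Cl | starting material
26 | CNP0259807.5 | CCCC[C@@H](C)/C=C/C(=O)NC1=C[C@](O)(/C=C/C=C/C=C/C(=O)NC2=C(O)CCC2=O)[C@@H]2O[C@@H]2C1=O | target

**Step count**

Total: 17 steps. Longest linear sequence: 10 steps (steps 1, 2, 3, 4, 8, 9, 10, 15, 16, 17).

**Steps most likely to fail**

Step 1. What may go wrong: incomplete enantiofacial or endo control, or slow addition, with an unsubstituted vinyl sulfone. The fallback sets out from 1 and 2 and returns at 3. The cycloaddition would be run with Et3N as achiral base catalyst, which should give the racemic endo adduct, that is 3 together with its mirror image, the (1S,4S,8S)-adduct F1. Preparative chromatography on a chiral stationary phase (amylose tris(3,5-dimethylphenylcarbamate), supercritical CO2/MeOH) would separate the two, and 3 continues into step 2.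

Step 8. What may go wrong: reluctant opening of the bicyclic lactol and slow addition to the neopentyl aldehyde, with the C1 alkoxide re-closing on C1′. The fallback sets out from 5 and returns at 12. The lactone of 5 would be opened with MeNH(OMe)·HCl and i-PrMgCl (THF, −20 °C) to the ring-opened C1-hydroxy Weinreb amide F2. Me3SiCl and imidazole would cap the C1 hydroxyl as the C1-O-trimethylsilyl Weinreb amide F3. Reduction with i-Bu2AlH (THF, −78 °C) would give the C1-silyloxy aldehyde F4, which can no longer close to a lactol. Olefination with lithiated 10 would give the C1-O-trimethylsilyl trienoate F5. Citric acid in MeOH at 0 °C would then remove only the secondary trimethylsilyl ether and give 12.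

Step 15. What may go wrong: base- and heat-induced degradation of the epoxy iodoenone, or stalling of the C–N coupling. The fallback sets out from 15 and returns at 23. Copper-catalysed azidation at room temperature (NaN3, CuI, sodium ascorbate, MeNHCH2CH2NHMe, EtOH/H2O) would give the 2-azidoenone F6. Staudinger reduction (PPh3, THF/H2O) would give the 2-aminoenone F7. The acylating agent would be made from aldehyde 21, generated from 20 as in step 14: olefination with the dianion of diethylphosphonoacetic acid (NaH, THF) gives (2E,4R)-4-methyloct-2-enoic acid F8, and (COCl)2 with catalytic DMF converts it to (2E,4R)-4-methyloct-2-enoyl chloride F9. N-Acylation of F7 with F9 (pyridine, CH2Cl2, 0 °C) would give 23.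

**Further compounds**

F1 | step 1 | (1S,4S,8S)-4-hydroxy-8-(phenylsulfonyl)-2-oxabicyclo[2.2.2]oct-5-en-3-one, mirror image of 3 | O=C1O[C@@H]2C=C[C@@]1(O)[C@@H](S(=O)(=O)c1ccccc1)C2
F2 | step 8 | ring-opened C1-hydroxy Weinreb amide (N-methoxy-N-methyl carboxamide at C4, configuration as in 11) | CON(C)C(=O)[C@@]1(O[Si](CC)(CC)CC)[C@H](S(=O)(=O)c2ccccc2)C[C@@H](O)[C@H]2O[C@@H]12
F3 | step 8 | C1-O-trimethylsilyl Weinreb amide | CON(C)C(=O)[C@@]1(O[Si](CC)(CC)CC)[C@H](S(=O)(=O)c2ccccc2)C[C@@H](O[Si](C)(C)C)[C@H]2O[C@@H]12
F4 | step 8 | C1-silyloxy aldehyde | O=C[C@@]1(O[Si](CC)(CC)CC)[C@H](S(=O)(=O)c2ccccc2)C[C@@H](O[Si](C)(C)C)[C@H]2O[C@@H]12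
F5 | step 8 | C1-O-trimethylsilyl trienoate (trimethylsilyl ether of 12) | C[Si](C)(C)CCOC(=O)/C=C/C=C/C=C/[C@@]1(O[Si](CC)(CC)CC)[C@H](S(=O)(=O)c2ccccc2)C[C@@H](O[Si](C)(C)C)[C@H]2O[C@@H]12
F6 | step 15 | 2-azidoenone (azide in place of iodine in 15) | C[Si](C)(C)CCOC(=O)/C=C/C=C/C=C/[C@@]1(O[Si](CC)(CC)CC)C=C(N=[N+]=[N-])C(=O)[C@H]2O[C@@H]12
F7 | step 15 | 2-aminoenone | C[Si](C)(C)CCOC(=O)/C=C/C=C/C=C/[C@@]1(O[Si](CC)(CC)CC)C=C(N)C(=O)[C@H]2O[C@@H]12
F8 | step 15 | (2E,4R)-4-methyloct-2-enoic acid | CCCC[C@@H](C)/C=C/C(O)=O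
F9 | step 15 | (2E,4R)-4-methyloct-2-enoyl chloride | CCCC[C@@H](C)/C=C/C(Cl)=O
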